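Ring A of the flavone (C4a, C5, C6, C7, C8, C8a) bears oxygen on C5, C7 and C8a and the C4 acyl carbon on C4a. This is the alternating pattern of three acetate units grown from a caffeoyl starter. Everything rests on disconnecting C4a–C8a. A magnesium-templated intramolecular Claisen condensation folds a linear methyl 9-aryl-3,5,7-trioxonon-8-enoate, whose aryl group carries a 4-benzyl ether and a 3-MOM ether. In one operation it forms the carbocycle, aromatises it and delivers the 2',4',6'-trihydroxychalcone. The chain is assembled in masked form on a dioxinone and released under neutral conditions. Ring C, the 3'-sulfate and deprotection follow by routine flavonoid chemistry.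

Key step: step 6

Assumption: the target is drawn as the hydrogen sulfate; aryl hydrogen sulfates are strong, hydrolytically fragile acids, so the ester is carried as its potassium salt and protonated only in the last, cold work-up.
Remark: polycarbonyl compounds are drawn as keto tautomers although they exist as keto–enol mixtures.

Step 1
Reactants: 1 4-(benzyloxy)-3-hydroxybenzaldehyde
Product: 2 4-(benzyloxy)-3-(methoxymethoxy)benzaldehyde
Conditions: MOMCl (1.3 equiv), iPr2NEt (1.6 equiv), CH2Cl2, 0 °C → rt
Reagents that add atoms: chloromethyl methyl ether, COCCl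
Why: Williamson-type O-alkylation of the only free phenol by the highly reactive α-chloro ether installs an acetal that withstands the bases, the heat and the iodine of steps 2–8 and is orthogonal to benzyl ethers.

Step 2
Reactants: 2 4-(benzyloxy)-3-(methoxymethoxy)benzaldehyde; 3 diethyl {2-[methoxy(methyl)amino]-2-oxoethyl}phosphonate
Product: 4 (E)-3-[4-(benzyloxy)-3-(methoxymethoxy)phenyl]-N-methoxy-N-methylprop-2-enamide
Conditions: LiCl (1.3 equiv), DBU (1.2 equiv), MeCN, rt
Reagents that add atoms: none
Why: Horner–Wadsworth–Emmons olefination under Masamune–Roush conditions is reliably E-selective with aromatic aldehydes and gives in one step the Weinreb amide that serves as acyl donor in step 4.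

Step 3
Reactants: 5 2,2,6-trimethyl-4H-1,3-dioxin-4-one; 6 acetyl chloride
Product: 8 2,2-dimethyl-6-(2-oxopropyl)-4H-1,3-dioxin-4-one, via lithium dienolate 7 (not isolated)
Conditions: 5 (2 equiv), LiN(SiMe3)2 (2 equiv), THF, −78 °C; 6 (1 equiv), −78 °C; cold 1 M HCl
Reagents that add atoms: none
Why: Crossed Claisen-type γ-C-acylation of the extended lithium dienolate 7 by an acid chloride is established for this dioxinone, and a twofold excess of 7 takes up the proton of the more acidic product.

Step 4
Reactants: 8 2,2-dimethyl-6-(2-oxopropyl)-4H-1,3-dioxin-4-one; 4 (E)-3-[4-(benzyloxy)-3-(methoxymethoxy)phenyl]-N-methoxy-N-methylprop-2-enamide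
Product: 11 6-{(E)-6-[4-(benzyloxy)-3-(methoxymethoxy)phenyl]-2,4-dioxohex-5-en-1-yl}-2,2-dimethyl-4H-1,3-dioxin-4-one, via dilithium dianion 9 (not isolated), via tetrahedral adduct 10 (not isolated)
Conditions: 8 (1.5 equiv), LiN(iPr)2 (3.1 equiv), THF, −78 → −40 °C; 4 (1 equiv), −78 → −20 °C; AcOH, −78 °C
Reagents that add atoms: none
Why: Dianion acylation in the manner of a Weinreb ketone synthesis: the last-formed terminal carbanion of 9 is its most nucleophilic site and adds 1,2 to amide 4, and the lithium-chelated adduct 10 persists until the quench, so that neither an acidic product nor an N–H leaving group (as from an imidazolide made in situ) is released to protonate 9.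

Step 5
Reactants: 11 6-{(E)-6-[4-(benzyloxy)-3-(methoxymethoxy)phenyl]-2,4-dioxohex-5-en-1-yl}-2,2-dimethyl-4H-1,3-dioxin-4-one
Product: 13 methyl (E)-9-[4-(benzyloxy)-3-(methoxymethoxy)phenyl]-3,5,7-trioxonon-8-enoate, via acylketene 12 (not isolated)
Conditions: MeOH (20 equiv), PhMe, 110 °C, sealed tube; evaporate, use crude
Reagents that add atoms: methanol, CO
Why: Thermal retro-hetero-Diels–Alder cleavage of the dioxinone expels acetone, and acylketene 12 is trapped by the large excess of methanol faster than by its own enol oxygen, which frees the open chain under neutral conditions, whereas a base would aromatise 11 in the aldol sense.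

Step 6
Reactants: 13 methyl (E)-9-[4-(benzyloxy)-3-(methoxymethoxy)phenyl]-3,5,7-trioxonon-8-enoate
Product: 15 (E)-4-(benzyloxy)-2',4',6'-trihydroxy-3-(methoxymethoxy)chalcone, via acylcyclohexanetrione 14 (not isolated)
Conditions: Mg(OMe)2 (5 equiv, solution in MeOH), MeOH–THF, rt → 60 °C; cold 0.5 M HCl to pH 4
Reagents that add atoms: none
Why: With excess Mg(OMe)2 every 1,3-dicarbonyl unit of 13 is deprotonated and bound to magnesium, so the ketone carbonyls C3, C5 and C7 are masked as enolate oxygens while the ester carbonyl C1 remains the only electrophile and is activated by coordination; C6 then attacks C1 and methoxide departs to give trione 14. The reaction type is the intramolecular Claisen (Dieckmann-type) condensation known for 3,5,7-triketo esters, cinnamoyl-terminated ones included, which gives acylphloroglucinols. The one ring formed (chain atoms C6, C5, C4, C3, C2, C1, which become C4a, C5, C6, C7, C8, C8a) closes in the 6-exo-trig mode, the carbonyl oxygen of C1 lying outside the ring. Aromatisation of 14 by tautomerisation and phenoxide formation is a thermodynamic sink, so the ring cannot reopen, reversible additions of methoxide or enolate to the enone drain into 15, and any 15 that closes to flavanone 16 on work-up is simply the intermediate of step 7. No stereocentre is formed and the E double bond is a spectator. The selectivity needed is C-acylation at C1 rather than aldol attack of C2 on C7 or O-acylation by an enol oxygen, and it is secured by complete enolisation of the ketones (no ketone electrophile is left), by the low electrophilicity of the conjugated, electron-rich cinnamoyl carbonyl C7, and by an ester rather than a carboxylate at C1.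

Step 7
Reactants: 15 (E)-4-(benzyloxy)-2',4',6'-trihydroxy-3-(methoxymethoxy)chalcone
Product: 17 4'-(benzyloxy)-5,7-dihydroxy-3'-(methoxymethoxy)flavone, via racemic flavanone 16 (not isolated)
Conditions: I2 (1.1 equiv), pyridine, 95 °C; aq. Na2S2O3
Reagents that add atoms: none
Why: In hot pyridine the 2',6'-dihydroxychalcone closes by 6-endo-trig oxa-Michael addition to racemic flavanone 16, which iodine dehydrogenates by C3 iodination of its enol and loss of HI (the iodine–pyridine flavanone-to-flavone oxidation), and because the solvent binds HI the MOM acetal is not exposed to the hot acid that iodine in DMSO would generate, while the transient C2 stereocentre disappears.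

Step 8
Reactants: 17 4'-(benzyloxy)-5,7-dihydroxy-3'-(methoxymethoxy)flavone
Product: 18 4',7-bis(benzyloxy)-5-hydroxy-3'-(methoxymethoxy)flavone
Conditions: BnBr (1.05 equiv), K2CO3 (1.2 equiv), DMF, rt
Reagents that add atoms: benzyl bromide, BrCc1ccccc1
Why: Williamson etherification is selective for the acidic 7-OH because the 5-OH is locked in a hydrogen bond to the C4 carbonyl and is not alkylated by one equivalent of halide with a weak base.

Step 9
Reactants: 18 4',7-bis(benzyloxy)-5-hydroxy-3'-(methoxymethoxy)flavone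
Product: 19 4',7-bis(benzyloxy)-3',5-dihydroxyflavone
Conditions: conc. HCl (cat.), MeOH–THF, 50 °C
Reagents that add atoms: none
Why: Acid-catalysed acetal exchange (MOM cleavage) frees only the 3'-OH, since aryl benzyl ethers and the flavone core are inert to dilute methanolic HCl.

Step 10
Reactants: 19 4',7-bis(benzyloxy)-3',5-dihydroxyflavone
Product: 20 potassium 4',7-bis(benzyloxy)-5-hydroxyflavon-3'-yl sulfate
Conditions: SO3·pyridine (3 equiv), pyridine, rt; aq. KHCO3 to pH 8; C18 or Sephadex LH-20
Reagents that add atoms: sulfur trioxide–pyridine complex, O=S(=O)([O-])[n+]1ccccc1; potassium hydrogencarbonate, [K+].OC([O-])=O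
Why: O-Sulfonation with an SO3–amine complex takes place at the only unchelated phenol, 3'-OH, the hydrogen-bonded 5-OH being the least reactive hydroxyl of a flavone towards such reagents, and neutralisation fixes the acid-labile monoester as its stable potassium salt.

Step 11
Reactants: 20 potassium 4',7-bis(benzyloxy)-5-hydroxyflavon-3'-yl sulfate
Product: 22 luteolin 3'-sulfate, via potassium luteolin 3'-sulfate 21 (not isolated)
Conditions: H2 (1 atm), 10% Pd/C, MeOH–THF–H2O, rt; filter, strip organic solvents cold; aq. HCl (1.0 equiv), 0 °C; C18 (H2O, then MeCN–H2O); freeze-dry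
Reagents that add atoms: none
Why: Catalytic hydrogenolysis cleaves both aryl benzyl ethers under neutral conditions that leave an aryl sulfate salt and the chromone C2–C3 double bond intact at atmospheric pressure, and a brief cold protonation in water followed by desalting then gives the hydrogen sulfate.

Compound list
1 | 4-(benzyloxy)-3-hydroxybenzaldehyde | O=Cc1ccc(OCc2ccccc2)c(O)c1 | starting material
2 | 4-(benzyloxy)-3-(methoxymethoxy)benzaldehyde | O=Cc1ccc(OCc2ccccc2)c(OCOC)c1 | intermediate
3 | diethyl {2-[methoxy(methyl)amino]-2-oxoethyl}phosphonate | CCOP(=O)(CC(=O)N(C)OC)OCC | starting material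
4 | (E)-3-[4-(benzyloxy)-3-(methoxymethoxy)phenyl]-N-methoxy-N-methylprop-2-enamide | CON(C)C(=O)/C=C/c1ccc(OCc2ccccc2)c(OCOC)c1 | intermediate
5 | 2,2,6-trimethyl-4H-1,3-dioxin-4-one | CC1=CC(=O)OC(C)(C)O1 | starting material
6 | acetyl chloride | CC(=O)Cl | starting material
7 | lithium dienolate of 5 (lithium 2,2-dimethyl-6-methylidene-1,3-dioxin-4-olate) | [Li+].C=C1C=C([O-])OC(C)(C)O1 | intermediate
8 | 2,2-dimethyl-6-(2-oxopropyl)-4H-1,3-dioxin-4-one | CC(=O)CC1=CC(=O)OC(C)(C)O1 | intermediate
9 | dilithium dianion of 8 (terminal enolate plus ring dienolate) | [Li+].[Li+].C=C([O-])C=C1C=C([O-])OC(C)(C)O1 | intermediate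
10 | dilithium salt of the tetrahedral N-methoxy-N-methyl adduct of 9 and 4 (racemic) | [Li+].[Li+].CON(C)C([O-])(CC(=O)C=C1C=C([O-])OC(C)(C)O1)/C=C/c1ccc(OCc2ccccc2)c(OCOC)c1 | intermediate
11 | 6-{(E)-6-[4-(benzyloxy)-3-(methoxymethoxy)phenyl]-2,4-dioxohex-5-en-1-yl}-2,2-dimethyl-4H-1,3-dioxin-4-one | CC1(C)OC(=O)C=C(CC(=O)CC(=O)/C=C/c2ccc(OCc3ccccc3)c(OCOC)c2)O1 | intermediate
12 | (8E)-9-[4-(benzyloxy)-3-(methoxymethoxy)phenyl]nona-1,8-diene-1,3,5,7-tetrone (acylketene) | O=C=CC(=O)CC(=O)CC(=O)/C=C/c1ccc(OCc2ccccc2)c(OCOC)c1 | intermediate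
13 | methyl (E)-9-[4-(benzyloxy)-3-(methoxymethoxy)phenyl]-3,5,7-trioxonon-8-enoate | COC(=O)CC(=O)CC(=O)CC(=O)/C=C/c1ccc(OCc2ccccc2)c(OCOC)c1 | intermediate
14 | 2-{(E)-3-[4-(benzyloxy)-3-(methoxymethoxy)phenyl]prop-2-enoyl}cyclohexane-1,3,5-trione | O=C1CC(=O)C(C(=O)/C=C/c2ccc(OCc3ccccc3)c(OCOC)c2)C(=O)C1 | intermediate
15 | (E)-4-(benzyloxy)-2',4',6'-trihydroxy-3-(methoxymethoxy)chalcone | O=C(/C=C/c1ccc(OCc2ccccc2)c(OCOC)c1)c1c(O)cc(O)cc1O | intermediate
16 | (±)-4'-(benzyloxy)-5,7-dihydroxy-3'-(methoxymethoxy)flavanone | O=C1CC(c2ccc(OCc3ccccc3)c(OCOC)c2)Oc2cc(O)cc(O)c12 | intermediate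
17 | 4'-(benzyloxy)-5,7-dihydroxy-3'-(methoxymethoxy)flavone | O=c1cc(-c2ccc(OCc3ccccc3)c(OCOC)c2)oc2cc(O)cc(O)c12 | intermediate
18 | 4',7-bis(benzyloxy)-5-hydroxy-3'-(methoxymethoxy)flavone | O=c1cc(-c2ccc(OCc3ccccc3)c(OCOC)c2)oc2cc(OCc3ccccc3)cc(O)c12 | intermediate
19 | 4',7-bis(benzyloxy)-3',5-dihydroxyflavone | O=c1cc(-c2ccc(OCc3ccccc3)c(O)c2)oc2cc(OCc3ccccc3)cc(O)c12 | intermediate
20 | potassium 4',7-bis(benzyloxy)-5-hydroxyflavon-3'-yl sulfate | [K+].O=c1cc(-c2ccc(OCc3ccccc3)c(OS(=O)(=O)[O-])c2)oc2cc(OCc3ccccc3)cc(O)c12 | intermediate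
21 | potassium luteolin 3'-sulfate | [K+].O=c1cc(-c2ccc(O)c(OS(=O)(=O)[O-])c2)oc2cc(O)cc(O)c12 | intermediate
22 | luteolin 3'-sulfate (hydrogen sulfate form; no stereocentre) | O=c1cc(-c2ccc(O)c(OS(=O)(=O)O)c2)oc2cc(O)cc(O)c12 | target

Total step count: 11. Longest linear sequence: 10 steps (steps 1, 2 and 4–11, from 1 to 22); step 3 is the short convergent branch.

Steps most likely to fail

1. Step 6.
- What may go wrong: the chain may fold in the aldol sense (C2 onto C7 with dehydration). It may also be O-acylated through an enol oxygen to a lactone, or be cut by retro-Claisen attack of methoxide before the ring closes.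
- Fallback: it sets out from 2 and comes back at 18; ring A is then bought instead of built.
- Commercial 2',4',6'-trihydroxyacetophenone is benzylated once at its unchelated 4'-OH (BnBr, 1 equiv, K2CO3, acetone). This gives 1-[4-(benzyloxy)-2,6-dihydroxyphenyl]ethan-1-one F1.
- Claisen–Schmidt condensation of F1 with 2 (KOH, EtOH, rt) gives (E)-4,4'-bis(benzyloxy)-2',6'-dihydroxy-3-(methoxymethoxy)chalcone F2.
- I2 in pyridine at 95 °C, as in step 7, carries F2 through (±)-4',7-bis(benzyloxy)-5-hydroxy-3'-(methoxymethoxy)flavanone F3 to 18.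

2. Step 4.
- What may go wrong: proton transfer may quench the dianion. Conjugate addition to the enamide may compete, and base-induced breakdown of the N-methoxy amide may leave the coupling incomplete.
- Fallback: it replaces acylation by aldol addition and oxidation. It sets out from 4 and from dianion 9 (made from 8) and comes back at 11.
- Reduction of 4 with iBu2AlH (THF, −78 °C) gives (E)-3-[4-(benzyloxy)-3-(methoxymethoxy)phenyl]prop-2-enal F4, a far better electrophile than the amide.
- 1,2-Addition of 9 to F4 (THF, −78 °C) gives racemic 6-{(E)-6-[4-(benzyloxy)-3-(methoxymethoxy)phenyl]-4-hydroxy-2-oxohex-5-en-1-yl}-2,2-dimethyl-4H-1,3-dioxin-4-one F5.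
- Oxidation of the allylic alcohol of F5 with Dess–Martin periodinane (NaHCO3, CH2Cl2, 0 °C) gives 11.

3. Step 11.
- What may go wrong: hydrogenolysis of a sparingly soluble amphiphilic salt may be slow. The C2–C3 double bond may be saturated on long exposure, and the sulfate may be lost by acid-catalysed hydrolysis during repeated handling of the ionic ester.
- Fallback: it carries the sulfate as a neutral protected diester. It sets out from 19 and comes back at 22.
- 2,2,2-Trichloroethyl chlorosulfate (ClS(=O)(=O)OCC(Cl)(Cl)Cl) with Et3N and DMAP in THF (0 °C → rt) sulfonates the 3'-OH. The product is the chromatographable 4',7-bis(benzyloxy)-5-hydroxyflavon-3'-yl 2,2,2-trichloroethyl sulfate F6.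
- Buffered catalytic transfer hydrogenolysis (Pd/C, HCO2NH4, MeOH) removes the trichloroethyl group and both benzyl ethers in one operation and gives ammonium luteolin 3'-sulfate F7.
- F7 is protonated cold and desalted as in step 11 to give 22.

Further compounds
F1 | step 6 | 1-[4-(benzyloxy)-2,6-dihydroxyphenyl]ethan-1-one | CC(=O)c1c(O)cc(OCc2ccccc2)cc1O
F2 | step 6 | (E)-4,4'-bis(benzyloxy)-2',6'-dihydroxy-3-(methoxymethoxy)chalcone | O=C(/C=C/c1ccc(OCc2ccccc2)c(OCOC)c1)c1c(O)cc(OCc2ccccc2)cc1O
F3 | step 6 | (±)-4',7-bis(benzyloxy)-5-hydroxy-3'-(methoxymethoxy)flavanone | O=C1CC(c2ccc(OCc3ccccc3)c(OCOC)c2)Oc2cc(OCc3ccccc3)cc(O)c12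
F4 | step 4 | (E)-3-[4-(benzyloxy)-3-(methoxymethoxy)phenyl]prop-2-enal | O=C/C=C/c1ccc(OCc2ccccc2)c(OCOC)c1
F5 | step 4 | racemic 6-{(E)-6-[4-(benzyloxy)-3-(methoxymethoxy)phenyl]-4-hydroxy-2-oxohex-5-en-1-yl}-2,2-dimethyl-4H-1,3-dioxin-4-one | CC1(C)OC(=O)C=C(CC(=O)CC(O)/C=C/c2ccc(OCc3ccccc3)c(OCOC)c2)O1
F6 | step 11 | 4',7-bis(benzyloxy)-5-hydroxyflavon-3'-yl 2,2,2-trichloroethyl sulfate | O=c1cc(-c2ccc(OCc3ccccc3)c(OS(=O)(=O)OCC(Cl)(Cl)Cl)c2)oc2cc(OCc3ccccc3)cc(O)c12
F7 | step 11 | ammonium luteolin 3'-sulfate | [NH4+].O=c1cc(-c2ccc(O)c(OS(=O)(=O)[O-])c2)oc2cc(O)cc(O)c12
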